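The data stem from a simulated flask with made-up constants; scatter was added.

At early times the readings seem to take sides: at 0.833 min Friday's run, with 0.10 mM protic impurity, shows ring 3 %, and Sunday's run, with 0.41 mM, shows 0 %.

| flask | starting material | protic impurity | remark | time |
|---|---|---|---|---|
| Friday's | 11 mM (fed, over 4.0 min) | 0.10 mM | run made earlier |  |
| Monday's | 11 mM (fed, over 4.0 min) | 0.21 mM | run made earlier |  |
| Sunday's | 11 mM (fed, over 4.0 min) | 0.41 mM | run made earlier |  |
| south | 11 mM (fed, over 4.0 min) | 0.120 mM |  | 4.0 min |
| east | 11 mM (fed, over 4.0 min) | 0.200 mM |  | 4.0 min |
| west | 11 mM (fed, over 4.0 min) | 0.400 mM |  | 4.0 min |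

| run | time / min | ring / % | open dimer / % |
|---|---|---|---|
| Friday's | 0.833 | 3 | 1 |
| Friday's | 1.50 | 11 | 1 |
| Friday's | 2.50 | 21 | 3 |
| Friday's | 3.00 | 27 | 5 |
| Friday's | 4.00 | 40 | 12 |
| Monday's | 0.333 | 1 | 0 |
| Monday's | 0.667 | 2 | 3 |
| Monday's | 1.00 | 5 | 2 |
| Monday's | 2.00 | 11 | 5 |
| Monday's | 4.00 | 36 | 12 |
| Sunday's | 0.833 | 0 | 2 |
| Sunday's | 1.50 | 13 | 4 |
| Sunday's | 2.50 | 21 | 4 |
| Sunday's | 3.00 | 26 | 3 |
| Sunday's | 4.00 | 39 | 13 |

(each reading ± 1.5 percentage points)

- percent here means starting material units held: one open dimer counts as two
- the analysis behind the earlier runs scatters by 1.5 percentage points, standard deviation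
- steps under discussion: starting material -> ring; 2 starting material -> open dimer; starting material + protic impurity -> quenched substrate; ring -> over-reaction product; ring <-> isomer of the product
- "hardly changes" means that all values lie within two and a half points (for a concentration: within two and a half percent of the largest)
- percentages count the whole charge, also what has not yet gone in

- share of ring in all that became ring or open dimer or over-reaction product or isomer of the product for south, east, west, in this order
- the shape of the row from first to last (rises all the way / hardly changes / falls, then rises / falls all the way / rises, then falls)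

One chemist reads that gap of 3 percentage points as impurity eating the first feed, and she expects the row to fall from south to west. The other answers that a reading scatters by 1.5 points, and that at 1.50 min the order reverses, Friday's ring 11 % against Sunday's 13 %. He makes the forecast: 76 %, 76 %, 76 %, so the row hardly changes. His ground is that "Even if quenching is fast, it only delays build-up".

My own reckoning keeps the balance of the protic impurity, the limiting reagent of the quench. Each impurity takes one starting material, so quenched substrate cannot pass impurity charged over starting material charged, which is 1.09 % for south and 3.64 % for west. Call this the quench ceiling.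

Between west and south, then, the quench can withdraw at most 2.5 points of the charge. Take that whole amount from ring in Friday's end readings, and ring's share of ring plus open dimer goes from 76.9 % to 75.7 %. I side with him on the shape. The ceiling gives no level, though, so the forecast's level remains his own, taken from the readings.

The simulation gives 65.3 %, 65.5 % and 65.8 % for south, east and west: the row hardly changes, so the expected fall fails and the forecast's shape stands, but its level lies 10 points too high.

    starting material → ring (k = 0.00727 s⁻¹)
    2 starting material → open dimer (k = 0.249 M⁻¹ s⁻¹)
    starting material + protic impurity → quenched substrate (k = 11.8 M⁻¹ s⁻¹)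
    ring → over-reaction product (k = 0.00144 s⁻¹)
    ring ⇌ isomer of the product (K = 0.420, k = 0.00113 s⁻¹)

South at 4.00 min holds over-reaction product 5.43 % and isomer of the product 3.58 %, and the quench step makes no difference to south's share. The first chemist keeps the early ground: at 2.00 min west holds starting material 29.3 % against south's 30.6 %, and at 4.00 min west holds 39.7 % against south's 40.1 %. The ceiling stands in both flasks: at 4.00 min quenched substrate is 1.09 % in south against 1.09 %, and 3.64 % in west against 3.64 %.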